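**Retrosynthetic overview**
- The Z-p-coumarate comes from the E-ester by photocatalytic E-to-Z isomerisation; the ester C–O bond comes from a Mitsunobu coupling of the ring-A allylic alcohol with p-coumaric acid, and the acrylate from a malonate by decarboxylative methylenation.
- The allylic alcohol comes from the ring-A enal (1,2-reduction).
- The decalin enal is cut in one operation to an acyclic enal/aldehyde/trisubstituted alkene: ring B forms first (C5–C10, hydrogen-atom-transfer-initiated 6-exo Giese cyclisation), then ring A (C3–C4, crossover aldol, then dehydration).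
- The only pre-set stereocentre (C7) comes from an organocatalytic malonate Michael addition to an enal; the enal comes from cross-metathesis and the chain from a Wittig reaction on hex-5-en-2-one.
- The benzene ring is bought with p-coumaric acid.

Assumption: decalin carbons are referred to by eudesmane numbering (C1–C15), and the trisubstituted alkene made in step 1 is carried as an E/Z mixture because it is consumed in step 6.

**Step 1**
Reactants: 1 hex-5-en-2-one; 2 (3-hydroxypropyl)triphenylphosphonium bromide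
Product: 4 (3E/Z)-4-methylocta-3,7-dien-1-ol, via lithium oxido ylide 3 (not isolated)
Conditions: 2, n-BuLi (2.0 equiv), THF, 0 °C; then 1, 0 °C to rt
Reagents that add atoms: none
Why: Wittig olefination of the methyl ketone with the non-stabilised γ-oxido ylide gives the trisubstituted alkene, whose E/Z ratio is irrelevant because this alkene is destroyed in step 6; no stereocentre is formed.

**Step 2**
Reactants: 4 (3E/Z)-4-methylocta-3,7-dien-1-ol; 5 (E)-but-2-enal
Product: 6 (2E,6E/Z)-9-hydroxy-6-methylnona-2,6-dienal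
Conditions: 5 (5 equiv), second-generation Hoveyda–Grubbs catalyst (H2IMes)Cl2Ru=CH(C6H4-2-O-i-Pr) (3 mol %), CH2Cl2, 40 °C
Reagents that add atoms: none
Why: Olefin cross-metathesis engages only the monosubstituted alkene (the trisubstituted one is too hindered) and the conjugated partner gives the E-enal with loss of propene.

**Step 3**
Reactants: 6 (2E,6E/Z)-9-hydroxy-6-methylnona-2,6-dienal; 7 dimethyl malonate
Product: 8 dimethyl 2-[(3R,6E/Z)-9-hydroxy-6-methyl-1-oxonon-6-en-3-yl]propanedioate
Conditions: 7 (2 equiv), (S)-2-[bis(3,5-bis(trifluoromethyl)phenyl)(trimethylsilyloxy)methyl]pyrrolidine (10 mol %), EtOH, 0 °C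
Reagents that add atoms: none
Why: Iminium-catalysed asymmetric Michael addition, in which the diarylprolinol silyl ether shields one face of the E-configured s-trans iminium ion so that malonate attacks the open face and sets the future C7 as R (about 90–95 % ee expected for a linear alkyl enal).

**Step 4**
Reactants: 8 dimethyl 2-[(3R,6E/Z)-9-hydroxy-6-methyl-1-oxonon-6-en-3-yl]propanedioate; 9 (triphenylphosphoranylidene)acetaldehyde
Product: 10 dimethyl 2-[(2E,5R,8E/Z)-11-hydroxy-8-methyl-1-oxoundeca-2,8-dien-5-yl]propanedioate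
Conditions: 9 (1.3 equiv), PhMe, 80 °C
Reagents that add atoms: none
Why: Wittig olefination with the stabilised, nearly neutral formyl ylide is E-selective and leaves the acidic malonate, the free alcohol and the non-epimerisable C7 centre untouched.

**Step 5**
Reactants: 10 dimethyl 2-[(2E,5R,8E/Z)-11-hydroxy-8-methyl-1-oxoundeca-2,8-dien-5-yl]propanedioate
Product: 11 dimethyl 2-[(2E,5R,8E/Z)-8-methyl-1,11-dioxoundeca-2,8-dien-5-yl]propanedioate
Conditions: TEMPO (2,2,6,6-tetramethylpiperidin-1-oxyl, 10 mol %), PhI(OAc)2 (1.2 equiv), CH2Cl2, rt; crude product used at once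
Reagents that add atoms: none
Why: Oxoammonium (TEMPO/PhI(OAc)2) oxidation is selective for the primary alcohol and, being non-basic, gives the β,γ-unsaturated aldehyde without moving the alkene into conjugation.

**Step 6**
Reactants: 11 dimethyl 2-[(2E,5R,8E/Z)-8-methyl-1,11-dioxoundeca-2,8-dien-5-yl]propanedioate
Product: 13 dimethyl 2-[(2R,4aS,8aR)-8-formyl-4a-methyl-1,2,3,4,4a,5,6,8a-octahydronaphthalen-2-yl]propanedioate, via aldol adduct 12 (not isolated)
Conditions: Fe(acac)3 (30 mol %), PhSiH3 (2.5 equiv), EtOH/(CH2OH)2 5:1, 0.01 M, 0 °C to rt; silica plug and solvent switch; then p-TsOH·H2O (10 mol %), PhMe, 60 °C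
Reagents that add atoms: none
Why: Mukaiyama-type hydrogen atom transfer from an iron hydride puts H on C1 and a tertiary radical on C10, which closes ring B by 6-exo Giese addition to the enal through a chair in which the malonyl group at C7 and the enal arm at C5 are equatorial and the C10 methyl is axial (so H5 is cis to H7 and trans to the methyl), the α-formyl radical is then reduced to the iron enolate, which closes ring A by intramolecular aldol addition to the C3 aldehyde (radical–polar crossover annulation), and acid dehydrates the aldol to the ring-A enal.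

**Step 7**
Reactants: 13 dimethyl 2-[(2R,4aS,8aR)-8-formyl-4a-methyl-1,2,3,4,4a,5,6,8a-octahydronaphthalen-2-yl]propanedioate
Product: 14 dimethyl 2-[(2R,4aS,8aR)-8-(hydroxymethyl)-4a-methyl-1,2,3,4,4a,5,6,8a-octahydronaphthalen-2-yl]propanedioate
Conditions: NaBH4, CeCl3·7H2O, MeOH, −40 °C
Reagents that add atoms: none
Why: Luche reduction gives clean 1,2-reduction of the enal and touches neither the malonate esters nor any stereocentre.

**Step 8**
Reactants: 14 dimethyl 2-[(2R,4aS,8aR)-8-(hydroxymethyl)-4a-methyl-1,2,3,4,4a,5,6,8a-octahydronaphthalen-2-yl]propanedioate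
Product: 16 methyl 2-[(2R,4aR,8aR)-8-(hydroxymethyl)-4a-methyl-1,2,3,4,4a,5,6,8a-octahydronaphthalen-2-yl]prop-2-enoate, via potassium half-malonate 15 (not isolated)
Conditions: KOH (1.05 equiv), MeOH/H2O, rt; then AcOH (1.1 equiv), Et2NH, 37 % aq. CH2O, 65 °C
Reagents that add atoms: formaldehyde, C=O
Why: Half-saponification of the malonate followed by Mannich condensation with formaldehyde and decarboxylative elimination (Mannich-type methylenation of a malonic half-ester) gives the α-methylene methyl ester without touching C7.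

**Step 9**
Reactants: 16 methyl 2-[(2R,4aR,8aR)-8-(hydroxymethyl)-4a-methyl-1,2,3,4,4a,5,6,8a-octahydronaphthalen-2-yl]prop-2-enoate; 17 (2E)-3-(4-hydroxyphenyl)prop-2-enoic acid
Product: 18 methyl 2-[(2R,4aR,8aR)-8-({[(2E)-3-(4-hydroxyphenyl)prop-2-enoyl]oxy}methyl)-4a-methyl-1,2,3,4,4a,5,6,8a-octahydronaphthalen-2-yl]prop-2-enoate
Conditions: 17 (1.1 equiv), PPh3, diisopropyl azodicarboxylate, THF, 0 °C to rt
Reagents that add atoms: none
Why: Mitsunobu esterification activates the primary allylic alcohol, and the carboxylic acid (far more acidic than the phenol) is the pronucleophile that reacts, so the phenol needs no protection.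

**Step 10**
Reactants: 18 methyl 2-[(2R,4aR,8aR)-8-({[(2E)-3-(4-hydroxyphenyl)prop-2-enoyl]oxy}methyl)-4a-methyl-1,2,3,4,4a,5,6,8a-octahydronaphthalen-2-yl]prop-2-enoate
Product: 19 methyl 2-[(2R,4aR,8aR)-8-({[(2Z)-3-(4-hydroxyphenyl)prop-2-enoyl]oxy}methyl)-4a-methyl-1,2,3,4,4a,5,6,8a-octahydronaphthalen-2-yl]prop-2-enoate
Conditions: fac-Ir(ppy)3 (1 mol %), MeCN, 450 nm LEDs, rt, argon; chromatographic removal and recycling of residual 18
Reagents that add atoms: none
Why: Triplet energy transfer from the excited iridium complex isomerises the E-cinnamate to the Z-isomer, which has the higher triplet energy and accumulates (photocatalytic contra-thermodynamic E-to-Z isomerisation), while the acrylate and the ring alkene are not sensitised and no stereocentre is touched.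

**Compound list**
1 | hex-5-en-2-one | CC(=O)CCC=C | starting material
2 | (3-hydroxypropyl)triphenylphosphonium bromide | OCCC[P+](c1ccccc1)(c1ccccc1)c1ccccc1.[Br-] | starting material
3 | lithium 3-(triphenylphosphoranylidene)propan-1-olate | [Li+].[O-]CCC=P(c1ccccc1)(c1ccccc1)c1ccccc1 | intermediate
4 | (3E/Z)-4-methylocta-3,7-dien-1-ol (E/Z mixture) | OCCC=C(C)CCC=C | intermediate
5 | (E)-but-2-enal | C/C=C/C=O | starting material
6 | (2E,6E/Z)-9-hydroxy-6-methylnona-2,6-dienal | O=C/C=C/CCC(C)=CCCO | intermediate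
7 | dimethyl malonate | COC(=O)CC(=O)OC | starting material
8 | dimethyl 2-[(3R,6E/Z)-9-hydroxy-6-methyl-1-oxonon-6-en-3-yl]propanedioate | O=CC[C@H](C(C(=O)OC)C(=O)OC)CCC(C)=CCCO | intermediate
9 | (triphenylphosphoranylidene)acetaldehyde | O=CC=P(c1ccccc1)(c1ccccc1)c1ccccc1 | starting material
10 | dimethyl 2-[(2E,5R,8E/Z)-11-hydroxy-8-methyl-1-oxoundeca-2,8-dien-5-yl]propanedioate | O=C/C=C/C[C@H](C(C(=O)OC)C(=O)OC)CCC(C)=CCCO | intermediate
11 | dimethyl 2-[(2E,5R,8E/Z)-8-methyl-1,11-dioxoundeca-2,8-dien-5-yl]propanedioate | O=C/C=C/C[C@H](C(C(=O)OC)C(=O)OC)CCC(C)=CCC=O | intermediate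
12 | dimethyl 2-[(2R,4aS,8aS)-8-formyl-7-hydroxy-4a-methyldecahydronaphthalen-2-yl]propanedioate (epimers at the carbinol and formyl-bearing carbons) | COC(=O)C(C(=O)OC)[C@@H]1CC[C@@]2(C)CCC(O)C(C=O)[C@@H]2C1 | intermediate
13 | dimethyl 2-[(2R,4aS,8aR)-8-formyl-4a-methyl-1,2,3,4,4a,5,6,8a-octahydronaphthalen-2-yl]propanedioate | COC(=O)C(C(=O)OC)[C@@H]1CC[C@@]2(C)CCC=C(C=O)[C@@H]2C1 | intermediate
14 | dimethyl 2-[(2R,4aS,8aR)-8-(hydroxymethyl)-4a-methyl-1,2,3,4,4a,5,6,8a-octahydronaphthalen-2-yl]propanedioate | COC(=O)C(C(=O)OC)[C@@H]1CC[C@@]2(C)CCC=C(CO)[C@@H]2C1 | intermediate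
15 | potassium 2-[(2R,4aS,8aR)-8-(hydroxymethyl)-4a-methyl-1,2,3,4,4a,5,6,8a-octahydronaphthalen-2-yl]-3-methoxy-3-oxopropanoate (epimers at the malonyl carbon) | COC(=O)C(C(=O)[O-])[C@@H]1CC[C@@]2(C)CCC=C(CO)[C@@H]2C1.[K+] | intermediate
16 | methyl 2-[(2R,4aR,8aR)-8-(hydroxymethyl)-4a-methyl-1,2,3,4,4a,5,6,8a-octahydronaphthalen-2-yl]prop-2-enoate | C=C(C(=O)OC)[C@@H]1CC[C@@]2(C)CCC=C(CO)[C@@H]2C1 | intermediate
17 | (2E)-3-(4-hydroxyphenyl)prop-2-enoic acid (trans-p-coumaric acid) | OC(=O)/C=C/c1ccc(O)cc1 | starting material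
18 | methyl 2-[(2R,4aR,8aR)-8-({[(2E)-3-(4-hydroxyphenyl)prop-2-enoyl]oxy}methyl)-4a-methyl-1,2,3,4,4a,5,6,8a-octahydronaphthalen-2-yl]prop-2-enoate | C=C(C(=O)OC)[C@@H]1CC[C@@]2(C)CCC=C(COC(=O)/C=C/c3ccc(O)cc3)[C@@H]2C1 | intermediate
19 | methyl 2-[(2R,4aR,8aR)-8-({[(2Z)-3-(4-hydroxyphenyl)prop-2-enoyl]oxy}methyl)-4a-methyl-1,2,3,4,4a,5,6,8a-octahydronaphthalen-2-yl]prop-2-enoate | C=C(C(=O)OC)[C@@H]1CC[C@@]2(C)CCC=C(COC(=O)/C=C\c3ccc(O)cc3)[C@@H]2C1 | target

The ring-fusion descriptor changes between 4aS (12–15) and 4aR (16, 18, 19) only because CIP priorities change when the malonate becomes the acrylate; the spatial arrangement is the same throughout, as the SMILES show.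

**Totals**
Total step count: 10. Longest linear sequence: 10 steps (1 to 19); every other partner (2, 5, 7, 9, 17) is bought.

**Three steps most likely to fail**

Step 6 (bicyclisation). Two things can go wrong. The chair preference that puts the C10 methyl axial is small, so the cis-fused C10 epimer may form in a sizeable amount and would have to be removed at 13 or 14. The iron enolate may also be protonated before it finds the C3 aldehyde, and a later aldol of the resulting dialdehyde would not be regioselective. The fallback sets out from 8 and comes back at 13, and replaces the aldol by an olefination that fixes the ring-A regiochemistry and the double bond. Knoevenagel condensation of 8 with diethyl (2-oxoethyl)phosphonate (piperidinium acetate, PhMe, water removal) gives dimethyl 2-[(5R)-2-(diethoxyphosphoryl)-11-hydroxy-8-methyl-1-oxoundeca-2,8-dien-5-yl]propanedioate F1. Oxidation as in step 5 gives dimethyl 2-[(5R)-2-(diethoxyphosphoryl)-8-methyl-1,11-dioxoundeca-2,8-dien-5-yl]propanedioate F2. Under the Fe(acac)3/PhSiH3 conditions the C10 radical adds to the doubly activated alkene, and the long-lived phosphonate-stabilised enolate closes ring A by intramolecular Horner–Wadsworth–Emmons olefination onto the saturated aldehyde, giving 13 directly with no dehydration. This Giese/olefination variant is untested, and it does not by itself improve the C10 selectivity.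

Step 10 (E-to-Z isomerisation). The photostationary mixture may hold too much 18, and the two isomers may be hard to separate. The fallback sets out from 16 and comes back at 19, and builds the cis alkene by semihydrogenation. Mitsunobu coupling of 16 with 3-(4-hydroxyphenyl)prop-2-ynoic acid (PPh3, diisopropyl azodicarboxylate, THF) gives methyl 2-[(2R,4aR,8aR)-8-({[3-(4-hydroxyphenyl)prop-2-ynoyl]oxy}methyl)-4a-methyl-1,2,3,4,4a,5,6,8a-octahydronaphthalen-2-yl]prop-2-enoate F3. Hydrogenation over Pd/CaCO3 poisoned with Pb(OAc)2 and quinoline (H2, 1 atm, EtOAc, stopped at one equivalent) gives 19.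

Step 1 (Wittig on an enolisable methyl ketone). The γ-oxido ylide is a strong base and may mostly enolise 1. The fallback sets out from 1 and comes back at 4, and makes the trisubstituted alkene by a Julia cyclopropylcarbinyl-to-homoallyl rearrangement. Addition of cyclopropylmagnesium bromide to 1 (THF, 0 °C) gives 2-cyclopropylhex-5-en-2-ol F4. Cold 48 % aqueous HBr opens it to (5E)-8-bromo-5-methylocta-1,5-diene F5 (mainly E, which does not matter). KOAc in DMF gives (3E)-4-methylocta-3,7-dien-1-yl acetate F6, and K2CO3 in MeOH gives 4.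

**Further compounds**
F1 | step 6 | dimethyl 2-[(5R)-2-(diethoxyphosphoryl)-11-hydroxy-8-methyl-1-oxoundeca-2,8-dien-5-yl]propanedioate | O=CC(=CC[C@H](C(C(=O)OC)C(=O)OC)CCC(C)=CCCO)P(=O)(OCC)OCC
F2 | step 6 | dimethyl 2-[(5R)-2-(diethoxyphosphoryl)-8-methyl-1,11-dioxoundeca-2,8-dien-5-yl]propanedioate | O=CC(=CC[C@H](C(C(=O)OC)C(=O)OC)CCC(C)=CCC=O)P(=O)(OCC)OCC
F3 | step 10 | methyl 2-[(2R,4aR,8aR)-8-({[3-(4-hydroxyphenyl)prop-2-ynoyl]oxy}methyl)-4a-methyl-1,2,3,4,4a,5,6,8a-octahydronaphthalen-2-yl]prop-2-enoate | C=C(C(=O)OC)[C@@H]1CC[C@@]2(C)CCC=C(COC(=O)C#Cc3ccc(O)cc3)[C@@H]2C1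
F4 | step 1 | 2-cyclopropylhex-5-en-2-ol (racemic) | CC(O)(CCC=C)C1CC1
F5 | step 1 | (5E)-8-bromo-5-methylocta-1,5-diene | BrCC/C=C(C)/CCC=C
F6 | step 1 | (3E)-4-methylocta-3,7-dien-1-yl acetate | CC(=O)OCC/C=C(C)/CCC=C
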